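**Strategy.** The ester C–O bond is kept and the benzene ring is taken apart instead. Arene C1 and C4–C6 come from a 2-pyrone that already carries the (S)-16-methyloctadecyl ester on its 3-position; arene C2 and C3, each with its oxygen, come from tris(trimethylsilyloxy)ethylene. One thermal operation (inverse-demand [4+2] addition, extrusion of CO2, loss of trimethylsilanol) closes the benzene ring and sets the ester carbon, O2 and O3 on three neighbouring ring carbons, the 1,2,3-pattern that the step exploits. The precursor is pyrone ester 10, reached by acylating (S)-16-methyloctadecan-1-ol, itself assembled by copper-catalysed coupling of a C5 Grignard reagent with a C14 bromide.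

Key step: step 6

Assumption: (S)-1-bromo-2-methylbutane 4 is bought as the single enantiomer and supplies C15–C18 and the C16 methyl with the S configuration already in place; the target has fifteen CH2 groups between the ester oxygen and C16.

**Step 1**
Reactants: 1 tetradecane-1,14-diol
Product: 2 14-bromotetradecan-1-ol
Conditions: 48% aq HBr (1.2 equiv), PhMe, reflux
Reagents that add atoms: hydrogen bromide, Br
Why: Nucleophilic substitution of one protonated primary hydroxyl by bromide; the monobromide should be favoured because it partitions into toluene away from the aqueous acid.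

**Step 2**
Reactants: 2 14-bromotetradecan-1-ol
Product: 3 [(14-bromotetradecyl)oxy](tert-butyl)dimethylsilane
Conditions: TBSCl, imidazole, CH2Cl2, 0 °C → rt
Reagents that add atoms: tert-butyldimethylsilyl chloride (TBSCl), CC(C)(C)[Si](C)(C)Cl
Why: Routine silylation of a primary alcohol, which removes the acidic proton that would quench the Grignard reagent of step 3.

**Step 3**
Reactants: 3 [(14-bromotetradecyl)oxy](tert-butyl)dimethylsilane; 4 (S)-1-bromo-2-methylbutane
Product: 6 (S)-tert-butyldimethyl[(16-methyloctadecyl)oxy]silane, via (S)-2-methylbutylmagnesium bromide 5 (not isolated)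
Conditions: 4, Mg, I2 (cat.), THF, 40 °C; then 3, Li2CuCl4 (3 mol%), THF, −10 °C → rt
Reagents that add atoms: none
Why: Copper-catalysed alkyl–alkyl Grignard cross-coupling of two primary partners forms the C14–C15 bond; C16 is β to magnesium, never becomes a carbanion or radical site and so keeps its S configuration, and the silyl ether is inert.

**Step 4**
Reactants: 6 (S)-tert-butyldimethyl[(16-methyloctadecyl)oxy]silane
Product: 7 (S)-16-methyloctadecan-1-ol
Conditions: camphorsulfonic acid (cat.), MeOH–CH2Cl2 1:1, rt
Reagents that add atoms: none
Why: Acid-catalysed methanolysis of a primary silyl ether, under conditions that cannot touch the saturated chain or its stereocenter.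

**Step 5**
Reactants: 7 (S)-16-methyloctadecan-1-ol; 8 2-oxo-2H-pyran-3-carboxylic acid
Product: 10 (S)-16-methyloctadecyl 2-oxo-2H-pyran-3-carboxylate, via 2-oxo-2H-pyran-3-carbonyl chloride 9 (not isolated)
Conditions: 8, (COCl)2, DMF (cat.), CH2Cl2, 0 °C → rt, evaporate; then 7, pyridine, CH2Cl2, 0 °C → rt
Reagents that add atoms: none
Why: Vilsmeier-type chlorination of the acid followed by nucleophilic acyl substitution by the primary alcohol; the weakly nucleophilic base, low temperature and absence of free alkoxide should spare the electrophilic C6 of the pyrone.

**Step 6**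
Reactants: 10 (S)-16-methyloctadecyl 2-oxo-2H-pyran-3-carboxylate; 11 tris(trimethylsilyloxy)ethylene
Product: 14 (S)-16-methyloctadecyl 2,3-bis(trimethylsilyloxy)benzoate, via bridged bicyclic lactone 12 (not isolated), via cyclohexadiene 13 (not isolated)
Conditions: 11 (4 equiv), dry PhMe, 120 °C, sealed tube; evaporate, use crude
Reagents that add atoms: none
Why: Proposed new method: the C3 ester lowers the LUMO of the pyrone diene (C3=C4–C5=C6), so the electron-rich silyl ketene acetal 11 should add across C3 and C6, its CH(OSiMe3) carbon bonding to C6 and its C(OSiMe3)2 carbon to C3, in a concerted asynchronous [4+2] process or through a zwitterion that collapses to the same 2-oxabicyclo[2.2.2]octenone 12; the closest known reaction type is the thermal inverse-electron-demand Diels–Alder reaction of 3-alkoxycarbonyl-2-pyrones with 1,1-dialkoxy- and 1,1,2-trialkoxyethylenes, from which this case differs only in having silyl instead of alkyl groups on the dienophile oxygens. The benzene ring is closed by this intermolecular [4+2] cycloaddition, which makes arene bonds C1–C2 and C3–C4 at once. Retro-[4+2] extrusion of CO2 from 12 then gives cyclohexadiene 13, and 1,2-elimination of trimethylsilanol (silyloxy group from the ketal carbon, hydrogen from the neighbouring CH) aromatises it. No stereocenter is created that survives: the sp3 centres of 12 and 13 are lost on aromatisation, and C16 of the chain is far from every reacting atom. The selectivity needed is ring closure at C3 after bonding at C6 instead of silyl transfer to the pyrone enolate (an open Michael-type adduct), which heating in a non-polar solvent without Lewis acid or fluoride should secure. Regiochemistry needs no control, because both dienophile carbons bear oxygen and either orientation ends in the same 2,3-dioxygenated benzoate.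

**Step 7**
Reactants: 14 (S)-16-methyloctadecyl 2,3-bis(trimethylsilyloxy)benzoate
Product: 15 Gentiside F, (S)-16-methyloctadecyl 2,3-dihydroxybenzoate
Conditions: MeOH–THF, citric acid (cat.), rt
Reagents that add atoms: none
Why: Aryl trimethylsilyl ethers are solvolysed by methanol with a trace of acid at room temperature, conditions too mild to transesterify the alkyl benzoate; any partly desilylated material from step 6 converges on the same product.

**Compound list**
1 | tetradecane-1,14-diol | OCCCCCCCCCCCCCCO | starting material
2 | 14-bromotetradecan-1-ol | OCCCCCCCCCCCCCCBr | intermediate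
3 | [(14-bromotetradecyl)oxy](tert-butyl)dimethylsilane | CC(C)(C)[Si](C)(C)OCCCCCCCCCCCCCCBr | intermediate
4 | (S)-1-bromo-2-methylbutane | CC[C@H](C)CBr | starting material
5 | (S)-2-methylbutylmagnesium bromide | CC[C@H](C)C[Mg]Br | intermediate (not isolated)
6 | (S)-tert-butyldimethyl[(16-methyloctadecyl)oxy]silane | CC[C@H](C)CCCCCCCCCCCCCCCO[Si](C)(C)C(C)(C)C | intermediate
7 | (S)-16-methyloctadecan-1-ol | CC[C@H](C)CCCCCCCCCCCCCCCO | intermediate
8 | 2-oxo-2H-pyran-3-carboxylic acid | O=C(O)C1=CC=COC1=O | starting material
9 | 2-oxo-2H-pyran-3-carbonyl chloride | O=C(Cl)C1=CC=COC1=O | intermediate (not isolated)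
10 | (S)-16-methyloctadecyl 2-oxo-2H-pyran-3-carboxylate | CC[C@H](C)CCCCCCCCCCCCCCCOC(=O)C1=CC=COC1=O | intermediate
11 | tris(trimethylsilyloxy)ethylene | C[Si](C)(C)OC=C(O[Si](C)(C)C)O[Si](C)(C)C | starting material
12 | bridged bicyclic lactone, (S)-16-methyloctadecyl 3-oxo-5,5,6-tris(trimethylsilyloxy)-2-oxabicyclo[2.2.2]oct-7-ene-4-carboxylate (ring stereocentres as a mixture, all lost later; chain centre S) | CC[C@H](C)CCCCCCCCCCCCCCCOC(=O)C12C=CC(OC1=O)C(O[Si](C)(C)C)C2(O[Si](C)(C)C)O[Si](C)(C)C | intermediate (not isolated)
13 | cyclohexadiene, (S)-16-methyloctadecyl 5,6,6-tris(trimethylsilyloxy)cyclohexa-1,3-diene-1-carboxylate (C5 as a mixture, lost later; chain centre S) | CC[C@H](C)CCCCCCCCCCCCCCCOC(=O)C1=CC=CC(O[Si](C)(C)C)C1(O[Si](C)(C)C)O[Si](C)(C)C | intermediate (not isolated)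
14 | (S)-16-methyloctadecyl 2,3-bis(trimethylsilyloxy)benzoate | CC[C@H](C)CCCCCCCCCCCCCCCOC(=O)c1cccc(O[Si](C)(C)C)c1O[Si](C)(C)C | intermediate
15 | Gentiside F, (S)-16-methyloctadecyl 2,3-dihydroxybenzoate | CC[C@H](C)CCCCCCCCCCCCCCCOC(=O)c1cccc(O)c1O | target

**Totals.** 7 steps in all; the longest linear sequence is 7 steps (1 → 15). The only stereocenter, C16, is bought in 4 and never becomes a reactive site.

**Steps most likely to fail**

Step 6. What may go wrong: bonding of 11 at pyrone C6 followed by silyl transfer to the pyrone enolate instead of ring closure, or consumption of 11 by the trimethylsilanol released before cycloaddition is complete. Fallback (known chemistry, the ring bought instead of built): setting out from alcohol 7, Steglich esterification with commercial 2,3-bis(benzyloxy)benzoic acid (DCC, cat. DMAP, CH2Cl2, rt) should give (S)-16-methyloctadecyl 2,3-bis(benzyloxy)benzoate F1. Hydrogenolysis of both benzyl ethers (H2, 10% Pd/C, EtOAc, rt) then comes back to the route at 15.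

Step 5. What may go wrong: opening of the pyrone ring by nucleophilic attack at C6 during chlorination or acylation, or hydrolysis of the acyl chloride back to the acid. Fallback: setting out from 7 and 8, a Mitsunobu esterification (PPh3, diisopropyl azodicarboxylate, THF, 0 °C → rt) activates the primary alcohol instead of the acid. The carboxylate of 8 is then the only nucleophile present and neither acyl chloride nor amine base is needed. The fallback comes back at 10 and no new compound arises (F0).

Step 3. What may go wrong: slow coupling of the β-branched Grignard reagent, so that homocoupling, reduction or elimination of the bromide take over. Fallback: setting out from 4, displacement with PhSO2Na (DMF, 80 °C) should give (S)-[(2-methylbutyl)sulfonyl]benzene F2. Deprotonation (n-BuLi, THF, −78 °C) gives [(2S)-2-methyl-1-(phenylsulfonyl)butyl]lithium F3. Alkylation of this anion with the unbranched bromide 3 (THF–DMPU, −78 °C → rt) gives tert-butyldimethyl{[(16S)-16-methyl-15-(phenylsulfonyl)octadecyl]oxy}silane F4 (mixture at C15). Reductive desulfonylation (6% Na/Hg, MeOH–THF, −20 °C) comes back to the route at 6. The hydrogen at C16 is β to the sulfonyl group and is not removed, so the configuration holds.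

**Further compounds**
F1 | step 6 | (S)-16-methyloctadecyl 2,3-bis(benzyloxy)benzoate | CC[C@H](C)CCCCCCCCCCCCCCCOC(=O)c1cccc(OCc2ccccc2)c1OCc1ccccc1
F0 | step 5 | none | none
F2 | step 3 | (S)-[(2-methylbutyl)sulfonyl]benzene | CC[C@H](C)CS(=O)(=O)c1ccccc1
F3 | step 3 | [(2S)-2-methyl-1-(phenylsulfonyl)butyl]lithium | CC[C@H](C)C([Li])S(=O)(=O)c1ccccc1
F4 | step 3 | tert-butyldimethyl{[(16S)-16-methyl-15-(phenylsulfonyl)octadecyl]oxy}silane | CC[C@H](C)C(CCCCCCCCCCCCCCO[Si](C)(C)C(C)(C)C)S(=O)(=O)c1ccccc1
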